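**Plan**

- Retrosynthesis: the C5 ester is cut first (Mitsunobu, with inversion) into hydroxy lactone 13 and side-chain acid 24. The lactone is then cut at the acrylate C=C (Wittig), at O1–C2 (lactonization) and, in the key step, at C2–C3 and C5–C6, which leaves PMB propargyl ether 1, methyl chloroformate 2 and (S)-glyceraldehyde acetonide 3. The acid is cut at C2'=C3' (Horner–Wadsworth–Emmons), C4'=C5' (cross-metathesis) and C9'–C10' (epoxide opening).
- Enabling feature: ring atoms C3–C4–C5 of the dihydropyranone are a propargyl ether in disguise. C3 is an acetylide carbon, and C5 is an oxygen-bearing propargylic carbon that becomes an acidic γ-position once C2 is attached. One three-carbon unit therefore reacts first as an acetylide (C2–C3) and then as an allenyl metal (C5–C6); the cis C3=C4 bond of the ring is the alkyne after syn-hydrogenation.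
- Forward order: one-flask three-component coupling; Lindlar reduction with closure of the six-membered lactone (the only ring); glycol cleavage and Wittig reaction for the E-acrylate; PMB removal; Mitsunobu union with the acid; acidolysis of both protecting groups.
- Stereochemistry: C6 comes from Felkin–Anh addition to 3, whose own stereocenter is then excised. C5 is set anti to C6 in the key step and inverted in the Mitsunobu step to give the cis pair. C6' comes from (R)-β-citronellene and C11' from (S)-propylene oxide. The Z alkene comes from Lindlar reduction; the E alkenes come from Wittig, cross-metathesis and Horner–Wadsworth–Emmons reactions.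

Key step: step 1

Assumption: the metalated ynoate is taken to add to 3 with the usual anti (closed SE2' transition state) and Felkin–Anh preferences; if the C5 epimer formed instead, step 12 would be run as a retentive carbodiimide esterification.

**Route**

Step 1
Reactants: 1 1-methoxy-4-[(prop-2-yn-1-yloxy)methyl]benzene (PMB propargyl ether); 2 methyl chloroformate; 3 (4S)-2,2-dimethyl-1,3-dioxolane-4-carbaldehyde ((S)-glyceraldehyde acetonide, freshly distilled)
Product: 7 methyl (4R,5R)-5-[(4S)-2,2-dimethyl-1,3-dioxolan-4-yl]-5-hydroxy-4-[(4-methoxyphenyl)methoxy]pent-2-ynoate, via lithium acetylide 4 (not isolated), via ynoate 5 (not isolated), via allenylzirconium 6 (not isolated)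
Conditions: n-BuLi (1.0 eq), THF, −78 °C; cannulate into 2 (1.0 eq), THF, −78 → −40 °C; LDA (1.1 eq), −78 °C; Cp2ZrCl2 (1.1 eq), −78 °C; 3 (1.2 eq), −78 → −30 °C; aq NH4Cl
Reagents that add atoms: none
Why: Lithium acetylide 4 is acylated at carbon by the chloroformate (C2–C3 of the lactone), which turns the oxygen-bearing CH2 of 5 into a γ-position that LDA deprotonates to a lithium cumulenolate; transmetalation gives the carbon-bound allenylzirconium 6, which adds to aldehyde 3 through a closed six-membered SE2' transition state at its oxygen-bearing terminus (C5–C6) and restores the alkyne. The closest known reactions are the chloroformate acylation of lithium acetylides and the zirconocene-mediated γ-selective aldol-type addition of metalated 4-alkoxybut-2-ynoates to α-alkoxy aldehydes; here both are run in one flask on a single three-carbon linchpin, and no ring is closed. C5 should be set anti to the new C6 hydroxyl by the chair-like SE2' transition state, and C6 by Felkin–Anh attack anti to the dioxolane C–O bond of 3. The step needs γ- rather than α-attack of the ambident ynoate anion, which the zirconium counter-ion should secure, and deprotonation rather than addition at the ynoate, which the hindered base at −78 °C and the inverse addition of 4 to 2 should secure.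

Step 2
Reactants: 7
Product: 9 (5R,6R)-6-[(4S)-2,2-dimethyl-1,3-dioxolan-4-yl]-5-[(4-methoxyphenyl)methoxy]-5,6-dihydro-2H-pyran-2-one, via Z-enoate 8 (not isolated)
Conditions: H2 (1 atm), Lindlar catalyst (Pd/CaCO3 poisoned with Pb(OAc)2), quinoline, EtOAc, rt; then PPTS (cat.), CH2Cl2, rt
Reagents that add atoms: none
Why: Lindlar semihydrogenation adds H2 syn to the alkyne to give Z-enoate 8, whose C6 hydroxyl then closes the six-membered lactone by 6-exo-trig acyl substitution under mild acid (lactonization) without touching C5, C6 or the acetonide.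

Step 3
Reactants: 9
Product: 12 tert-butyl (2E)-3-[(2S,3R)-3-[(4-methoxyphenyl)methoxy]-6-oxo-3,6-dihydro-2H-pyran-2-yl]prop-2-enoate, via diol 10 (not isolated), via aldehyde 11 (not isolated)
Conditions: H5IO6 (1.5 eq), EtOAc, 0 °C → rt; filter; Ph3P=CHCO2tBu (1.3 eq), CH2Cl2, 0 °C
Reagents that add atoms: tert-butyl (triphenylphosphoranylidene)acetate, CC(C)(C)OC(=O)C=P(c1ccccc1)(c1ccccc1)c1ccccc1
Why: Periodic acid hydrolyses the terminal acetonide and cleaves the resulting 1,2-diol 10 (Malaprade glycol cleavage) to aldehyde 11, which is trapped at once by the stabilized ylide in an E-selective Wittig olefination; the ring oxygen is acylated and the C5 oxygen is a poorly leaving PMB ether, so C6 should keep its configuration.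

Step 4
Reactants: 12
Product: 13 tert-butyl (2E)-3-[(2S,3R)-3-hydroxy-6-oxo-3,6-dihydro-2H-pyran-2-yl]prop-2-enoate
Conditions: DDQ (1.3 eq), CH2Cl2/pH 7 buffer, 0 °C → rt
Reagents that add atoms: none
Why: DDQ oxidizes the electron-rich p-methoxybenzyl ether to an oxocarbenium ion that water hydrolyses (oxidative PMB cleavage), while the electron-poor enoates and the lactone are inert.

Step 5
Reactants: 14 (3R)-3,7-dimethylocta-1,6-diene ((R)-β-citronellene)
Product: 16 (4R)-4-methylhex-5-en-1-ol, via aldehyde 15 (not isolated)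
Conditions: O3 (1.0 eq, Sudan red 7B end point), CH2Cl2/MeOH, −78 °C; NaBH4, −78 °C → rt
Reagents that add atoms: ozone, [O-][O+]=O
Why: Ozone attacks the electron-rich trisubstituted alkene much faster than the monosubstituted one (chemoselective ozonolysis), and borohydride reduces aldehyde 15 in the same flask; the methyl-bearing stereocenter is not involved.

Step 6
Reactants: 16
Product: 17 (3R)-6-bromo-3-methylhex-1-ene
Conditions: CBr4, PPh3, CH2Cl2, 0 °C
Reagents that add atoms: tetrabromomethane, BrC(Br)(Br)Br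
Why: Appel bromination converts the primary alcohol into the bromide by SN2 displacement of an alkoxyphosphonium ion under neutral conditions.

Step 7
Reactants: 17; 18 (2S)-2-methyloxirane ((S)-propylene oxide)
Product: 20 (2S,7R)-7-methylnon-8-en-2-ol, via Grignard reagent 19 (not isolated)
Conditions: Mg, THF, rt; CuI (10 mol %), 18, −30 → 0 °C; aq NH4Cl
Reagents that add atoms: none
Why: Copper-catalyzed opening of the terminal epoxide by the Grignard reagent occurs at the unsubstituted CH2, so the C–O stereocenter of 18 is carried over unchanged as the (S)-carbinol.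

Step 8
Reactants: 20
Product: 21 tert-butyl(dimethyl){[(2S,7R)-7-methylnon-8-en-2-yl]oxy}silane
Conditions: TBSCl, imidazole, DMF, rt
Reagents that add atoms: tert-butyldimethylsilyl chloride, CC(C)(C)[Si](C)(C)Cl
Why: Standard silylation of the secondary alcohol with the silyl chloride and imidazole protects it through the olefinations and the Mitsunobu reaction.

Step 9
Reactants: 21
Product: 22 (2E,4R,9S)-9-{[tert-butyl(dimethyl)silyl]oxy}-2,4-dimethyldec-2-enal
Conditions: methacrolein (5 eq), second-generation Hoveyda–Grubbs catalyst (H2IMes)Cl2Ru=CH(C6H4-2-OiPr) (5 mol %), CH2Cl2, 40 °C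
Reagents that add atoms: methacrolein, CC(=C)C=O
Why: Olefin cross-metathesis of the terminal alkene with excess methacrolein should give the trisubstituted E-enal under thermodynamic control, the allylic stereocenter being untouched.

Step 10
Reactants: 22
Product: 23 ethyl (2E,4E,6R,11S)-11-{[tert-butyl(dimethyl)silyl]oxy}-4,6-dimethyldodeca-2,4-dienoate
Conditions: (EtO)2P(O)CH2CO2Et, NaH, THF, 0 °C → rt
Reagents that add atoms: triethyl phosphonoacetate, CCOC(=O)CP(=O)(OCC)OCC
Why: Horner–Wadsworth–Emmons olefination of the enal with the stabilized phosphonate anion gives the new double bond with E geometry.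

Step 11
Reactants: 23
Product: 24 (2E,4E,6R,11S)-11-{[tert-butyl(dimethyl)silyl]oxy}-4,6-dimethyldodeca-2,4-dienoic acid
Conditions: LiOH, THF/MeOH/H2O, rt; 1 M HCl to pH 3
Reagents that add atoms: lithium hydroxide, [Li+].[OH-]
Why: Saponification of the ethyl ester with LiOH leaves the silyl ether and the diene geometry intact and gives the acid for the coupling.

Step 12
Reactants: 13; 24
Product: 25 (2S,3S)-2-[(1E)-3-tert-butoxy-3-oxoprop-1-en-1-yl]-6-oxo-3,6-dihydro-2H-pyran-3-yl (2E,4E,6R,11S)-11-{[tert-butyl(dimethyl)silyl]oxy}-4,6-dimethyldodeca-2,4-dienoate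
Conditions: PPh3 (1.5 eq), DIAD (1.5 eq), toluene, −20 → 0 °C
Reagents that add atoms: none
Why: Mitsunobu esterification activates the C5 hydroxyl of 13 as an alkoxyphosphonium ion that the carboxylate of 24 displaces by SN2 with inversion, which turns the trans relation of C5 and C6 into the cis relation of the target while the ester is formed.

Step 13
Reactants: 25
Product: 26 (2E)-3-[(2S,3S)-3-{[(2E,4E,6R,11S)-11-hydroxy-4,6-dimethyldodeca-2,4-dienoyl]oxy}-6-oxo-3,6-dihydro-2H-pyran-2-yl]prop-2-enoic acid (target)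
Conditions: TFA/CH2Cl2/H2O (10:10:1), 0 °C → rt; evaporate; MeOH, rt
Reagents that add atoms: none
Why: Acidolysis cleaves the tert-butyl ester by loss of the tert-butyl cation and the silyl ether by protodesilylation, while the lactone, the allylic ester and the alkenes are stable to acid, so the elimination-prone 5-acyloxy lactone never meets a base.

**Compound list**

1 | 1-methoxy-4-[(prop-2-yn-1-yloxy)methyl]benzene | C#CCOCc1ccc(OC)cc1 | starting material
2 | methyl chloroformate | COC(=O)Cl | starting material
3 | (4S)-2,2-dimethyl-1,3-dioxolane-4-carbaldehyde | O=C[C@@H]1COC(C)(C)O1 | starting material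
4 | lithium 3-[(4-methoxyphenyl)methoxy]prop-1-yn-1-ide | [Li]C#CCOCc1ccc(OC)cc1 | intermediate
5 | methyl 4-[(4-methoxyphenyl)methoxy]but-2-ynoate | COC(=O)C#CCOCc1ccc(OC)cc1 | intermediate
6 | chlorobis(cyclopentadienyl){1-methoxy-4-[(4-methoxyphenyl)methoxy]-1-oxobuta-2,3-dien-2-yl}zirconium (rings drawn sigma-bonded) | COC(=O)C(=C=COCc1ccc(OC)cc1)[Zr](Cl)(C1C=CC=C1)C1C=CC=C1 | intermediate
7 | methyl (4R,5R)-5-[(4S)-2,2-dimethyl-1,3-dioxolan-4-yl]-5-hydroxy-4-[(4-methoxyphenyl)methoxy]pent-2-ynoate | COC(=O)C#C[C@@H](OCc1ccc(OC)cc1)[C@@H](O)[C@@H]1COC(C)(C)O1 | intermediate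
8 | methyl (2Z,4R,5R)-5-[(4S)-2,2-dimethyl-1,3-dioxolan-4-yl]-5-hydroxy-4-[(4-methoxyphenyl)methoxy]pent-2-enoate | COC(=O)/C=C\[C@@H](OCc1ccc(OC)cc1)[C@@H](O)[C@@H]1COC(C)(C)O1 | intermediate
9 | (5R,6R)-6-[(4S)-2,2-dimethyl-1,3-dioxolan-4-yl]-5-[(4-methoxyphenyl)methoxy]-5,6-dihydro-2H-pyran-2-one | COc1ccc(CO[C@@H]2C=CC(=O)O[C@H]2[C@@H]2COC(C)(C)O2)cc1 | intermediate
10 | (5R,6S)-6-[(1S)-1,2-dihydroxyethyl]-5-[(4-methoxyphenyl)methoxy]-5,6-dihydro-2H-pyran-2-one | COc1ccc(CO[C@@H]2C=CC(=O)O[C@H]2[C@@H](O)CO)cc1 | intermediate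
11 | (2R,3R)-3-[(4-methoxyphenyl)methoxy]-6-oxo-3,6-dihydro-2H-pyran-2-carbaldehyde | COc1ccc(CO[C@@H]2C=CC(=O)O[C@H]2C=O)cc1 | intermediate
12 | tert-butyl (2E)-3-[(2S,3R)-3-[(4-methoxyphenyl)methoxy]-6-oxo-3,6-dihydro-2H-pyran-2-yl]prop-2-enoate | COc1ccc(CO[C@@H]2C=CC(=O)O[C@H]2/C=C/C(=O)OC(C)(C)C)cc1 | intermediate
13 | tert-butyl (2E)-3-[(2S,3R)-3-hydroxy-6-oxo-3,6-dihydro-2H-pyran-2-yl]prop-2-enoate | O[C@@H]1C=CC(=O)O[C@H]1/C=C/C(=O)OC(C)(C)C | intermediate
14 | (3R)-3,7-dimethylocta-1,6-diene | C=C[C@H](C)CCC=C(C)C | starting material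
15 | (4R)-4-methylhex-5-enal | C=C[C@H](C)CCC=O | intermediate
16 | (4R)-4-methylhex-5-en-1-ol | C=C[C@H](C)CCCO | intermediate
17 | (3R)-6-bromo-3-methylhex-1-ene | C=C[C@H](C)CCCBr | intermediate
18 | (2S)-2-methyloxirane | C[C@H]1CO1 | starting material
19 | bromo[(4R)-4-methylhex-5-en-1-yl]magnesium | C=C[C@H](C)CCC[Mg]Br | intermediate
20 | (2S,7R)-7-methylnon-8-en-2-ol | C=C[C@H](C)CCCC[C@H](C)O | intermediate
21 | tert-butyl(dimethyl){[(2S,7R)-7-methylnon-8-en-2-yl]oxy}silane | C=C[C@H](C)CCCC[C@H](C)O[Si](C)(C)C(C)(C)C | intermediate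
22 | (2E,4R,9S)-9-{[tert-butyl(dimethyl)silyl]oxy}-2,4-dimethyldec-2-enal | O=C/C(C)=C/[C@H](C)CCCC[C@H](C)O[Si](C)(C)C(C)(C)C | intermediate
23 | ethyl (2E,4E,6R,11S)-11-{[tert-butyl(dimethyl)silyl]oxy}-4,6-dimethyldodeca-2,4-dienoate | CCOC(=O)/C=C/C(C)=C/[C@H](C)CCCC[C@H](C)O[Si](C)(C)C(C)(C)C | intermediate
24 | (2E,4E,6R,11S)-11-{[tert-butyl(dimethyl)silyl]oxy}-4,6-dimethyldodeca-2,4-dienoic acid | OC(=O)/C=C/C(C)=C/[C@H](C)CCCC[C@H](C)O[Si](C)(C)C(C)(C)C | intermediate
25 | (2S,3S)-2-[(1E)-3-tert-butoxy-3-oxoprop-1-en-1-yl]-6-oxo-3,6-dihydro-2H-pyran-3-yl (2E,4E,6R,11S)-11-{[tert-butyl(dimethyl)silyl]oxy}-4,6-dimethyldodeca-2,4-dienoate | CC(/C=C/C(=O)O[C@H]1C=CC(=O)O[C@H]1/C=C/C(=O)OC(C)(C)C)=C\[C@H](C)CCCC[C@H](C)O[Si](C)(C)C(C)(C)C | intermediate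
26 | (2E)-3-[(2S,3S)-3-{[(2E,4E,6R,11S)-11-hydroxy-4,6-dimethyldodeca-2,4-dienoyl]oxy}-6-oxo-3,6-dihydro-2H-pyran-2-yl]prop-2-enoic acid | CC(/C=C/C(=O)O[C@H]1C=CC(=O)O[C@H]1/C=C/C(=O)O)=C\[C@H](C)CCCC[C@H](C)O | target

**Step count and risks**

Total steps: 13. Longest linear sequence: 9 (steps 5 to 11, then 12 and 13); the lactone branch is steps 1 to 4.

Steps most likely to fail:

1. Step 1. The aldehyde may attack the ester-bearing carbon of the ambident ynoate anion (allenoate formation), or the anti and Felkin–Anh preferences may erode. The fallback sets out from 1 and 3 and comes back at 7; it reverses the order of events and brings the ester in last by carbonylation. Ether 1 is C-silylated (n-BuLi, Me3SiCl) to the silylalkyne F1. F1 is lithiated at the propargylic CH2 (t-BuLi, THF, −78 °C), transmetalated with Ti(OiPr)4 and added to 3 as an allenyltitanium, which carries no ester and reacts only at the oxygen-bearing carbon (anti), to give the silylated adduct F2. K2CO3 in MeOH gives the terminal alkyne F3. Oxidative methoxycarbonylation of the terminal alkyne (PdCl2 cat., CuCl2, NaOAc, CO, MeOH) should then return 7.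

2. Step 3. The p-methoxybenzyloxy group may be lost by β-elimination, or the ring carbon next to the formyl group of 11 may epimerize, before the olefination; the elimination is driven by aromatization to a 2-pyranone. The fallback sets out from 9 and comes back at 12 without any aldehyde. Aqueous acetic acid removes the acetonide and diol 10 is isolated. Garegg–Samuelsson deoxygenation (PPh3, I2, imidazole, toluene, 80 °C) turns the terminal diol into the vinyl lactone F4. Cross-metathesis of F4 with tert-butyl acrylate (second-generation Hoveyda–Grubbs catalyst as in step 9) should give 12.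

3. Step 12. The activated C5 oxygen may be lost by elimination towards the aromatic 2-pyranone, or the carboxylate may attack with allylic transposition or with retention instead of clean inversion. The fallback sets out from 13 and comes back at 25; it inverts C5 by oxidation and reduction and then forms the ester with retention. Dess–Martin periodinane (NaHCO3, CH2Cl2) oxidizes 13 to the keto lactone F5. Reduction with NaBH4 and CeCl3·7H2O (MeOH, −78 °C; Luche conditions), with hydride arriving on the face opposite the C6 substituent, should give the cis alcohol F6. Carbodiimide esterification of F6 with 24 (DCC, DMAP, CH2Cl2, 0 °C) should give 25.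

**Further compounds**

F1 | step 1 | {3-[(4-methoxyphenyl)methoxy]prop-1-yn-1-yl}(trimethyl)silane | COc1ccc(COCC#C[Si](C)(C)C)cc1
F2 | step 1 | (1R,2R)-1-[(4S)-2,2-dimethyl-1,3-dioxolan-4-yl]-2-[(4-methoxyphenyl)methoxy]-4-(trimethylsilyl)but-3-yn-1-ol | C[Si](C)(C)C#C[C@@H](OCc1ccc(OC)cc1)[C@@H](O)[C@@H]1COC(C)(C)O1
F3 | step 1 | (1R,2R)-1-[(4S)-2,2-dimethyl-1,3-dioxolan-4-yl]-2-[(4-methoxyphenyl)methoxy]but-3-yn-1-ol | C#C[C@@H](OCc1ccc(OC)cc1)[C@@H](O)[C@@H]1COC(C)(C)O1
F4 | step 3 | (5R,6S)-6-ethenyl-5-[(4-methoxyphenyl)methoxy]-5,6-dihydro-2H-pyran-2-one | COc1ccc(CO[C@@H]2C=CC(=O)O[C@H]2C=C)cc1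
F5 | step 12 | tert-butyl (2E)-3-[(2S)-3,6-dioxo-3,6-dihydro-2H-pyran-2-yl]prop-2-enoate | O=C1C=CC(=O)O[C@H]1/C=C/C(=O)OC(C)(C)C
F6 | step 12 | tert-butyl (2E)-3-[(2S,3S)-3-hydroxy-6-oxo-3,6-dihydro-2H-pyran-2-yl]prop-2-enoate | O[C@H]1C=CC(=O)O[C@H]1/C=C/C(=O)OC(C)(C)C
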